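**Retrosynthetic overview**

1. Numbering used below (germacrane type): C1=C10(Me) is the Z alkene, C2 the CH2 next to C1, C3 the angelate carbinol, C4(Me)=C5 the E alkene, C6 the acetate carbinol, C7 the isopropyl carbon, C8 and C9 the two ring CH2 groups.
2. Endgame: the angelate (C3) and then the acetate (C6, after desilylation) are put on a ten-membered ring alcohol that leaves the key step with only its C3 hydroxyl free.
3. Key disconnection C9–C10 with opening of a template ring: the homoallylic unit O–C3–C2–C1=C10(Me) of the target is folded back into a 5-methyl-2,3-dihydrofuran (ring atoms O, C3, C2, C1, C10). Nickel-catalysed coupling of its C10(sp2)–O bond with a B-alkyl group made from a C8=C9 vinyl group closes the ten-membered ring, opens the five-membered ring with retention (Z alkene) and frees the C3 hydroxyl.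
4. The dihydrofuran comes from a homopropargylic alcohol (gold-catalysed 5-endo-dig cyclisation) made by catalytic asymmetric propargylation of an E enal (sets C3). The enal comes from a catalytic asymmetric anti allylboration of ethyl (2E)-2-methyl-4-oxobut-2-enoate with an (E)-γ-isopropylallyl boronate (sets C6 and C7, brings the vinyl group; the E alkene is bought in).
5. Ring order: the five-membered oxygen ring (template, step 8) first, then the ten-membered carbocycle (step 9), formed in the event that destroys the template.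

Key step: step 9

Assumption: the (R)-configured BINOL phosphoric acid is taken to direct the allyl or propargyl group to the Re face of an unsaturated aldehyde, which gives 6R with the (R)-acid in step 2 and 3S with the (S)-acid in step 6; if the sense proves opposite, the antipodal acid is used in each step.

**Route**

Step 1
Reactants: 1 (E)-4-methylpent-2-ene
Product: 3 4,4,5,5-tetramethyl-2-[(2E)-4-methylpent-2-en-1-yl]-1,3,2-dioxaborolane, via allylpotassium 2 (not isolated)
Conditions: n-BuLi, KOt-Bu, THF, −78 to −50 °C; then 2-isopropoxy-4,4,5,5-tetramethyl-1,3,2-dioxaborolane, −78 °C; H2O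
Reagents that add atoms: 2-isopropoxy-4,4,5,5-tetramethyl-1,3,2-dioxaborolane, CC(C)OB1OC(C)(C)C(C)(C)O1
Why: Schlosser-base metalation at the allylic methyl group should give the (E)-allylpotassium, which keeps its geometry below −50 °C and is borylated at its unsubstituted terminus, as in the standard preparation of (E)-crotylboronates.

Step 2
Reactants: 3 4,4,5,5-tetramethyl-2-[(2E)-4-methylpent-2-en-1-yl]-1,3,2-dioxaborolane; 4 ethyl (2E)-2-methyl-4-oxobut-2-enoate
Product: 6 ethyl (2E,4R,5R)-4-hydroxy-2-methyl-5-(propan-2-yl)hepta-2,6-dienoate, via pinacol borate ester 5 (not isolated)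
Conditions: (R)-3,3′-bis(2,4,6-triisopropylphenyl)-1,1′-binaphthyl-2,2′-diyl hydrogen phosphate ((R)-TRIP, 5 mol%), 4 Å MS, toluene, −30 °C; then H2O
Reagents that add atoms: none
Why: Chiral phosphoric acid-catalysed allylboration through a closed chair transition state, in which the E geometry of the boronate should fix the anti relation of C6 and C7 and the acid should select the aldehyde face that makes C6 R, the aldehyde reacting in preference to the enoate.

Step 3
Reactants: 6 ethyl (2E,4R,5R)-4-hydroxy-2-methyl-5-(propan-2-yl)hepta-2,6-dienoate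
Product: 7 ethyl (2E,4R,5R)-4-[(tert-butyldimethylsilyl)oxy]-2-methyl-5-(propan-2-yl)hepta-2,6-dienoate
Conditions: t-BuMe2SiOTf, 2,6-lutidine, CH2Cl2, −78 to 0 °C
Reagents that add atoms: tert-butyldimethylsilyl trifluoromethanesulfonate, CC(C)(C)[Si](C)(C)OS(=O)(=O)C(F)(F)F
Why: Silylation of a hindered secondary allylic alcohol with the silyl triflate gives an ether that is inert to hydride, organolithium, borane and low-valent nickel.

Step 4
Reactants: 7 ethyl (2E,4R,5R)-4-[(tert-butyldimethylsilyl)oxy]-2-methyl-5-(propan-2-yl)hepta-2,6-dienoate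
Product: 8 (2E,4R,5R)-4-[(tert-butyldimethylsilyl)oxy]-2-methyl-5-(propan-2-yl)hepta-2,6-dien-1-ol
Conditions: i-Bu2AlH (2.2 equiv), CH2Cl2, −78 °C; aq. Rochelle salt
Reagents that add atoms: none
Why: 1,2-Reduction of the conjugated ester by i-Bu2AlH should give the allylic alcohol without touching the alkenes or the silyl ether.

Step 5
Reactants: 8 (2E,4R,5R)-4-[(tert-butyldimethylsilyl)oxy]-2-methyl-5-(propan-2-yl)hepta-2,6-dien-1-ol
Product: 9 (2E,4R,5R)-4-[(tert-butyldimethylsilyl)oxy]-2-methyl-5-(propan-2-yl)hepta-2,6-dienal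
Conditions: 2,2,6,6-tetramethylpiperidin-1-oxyl (10 mol%), PhI(OAc)2, CH2Cl2, rt
Reagents that add atoms: none
Why: Oxoammonium-mediated oxidation of the primary allylic alcohol stops at the enal and should not isomerise the E alkene.

Step 6
Reactants: 9 (2E,4R,5R)-4-[(tert-butyldimethylsilyl)oxy]-2-methyl-5-(propan-2-yl)hepta-2,6-dienal; 10 4,4,5,5-tetramethyl-2-(propa-1,2-dien-1-yl)-1,3,2-dioxaborolane
Product: 12 (4S,5E,7R,8R)-7-[(tert-butyldimethylsilyl)oxy]-5-methyl-8-(propan-2-yl)deca-5,9-dien-1-yn-4-ol, via pinacol borate ester 11 (not isolated)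
Conditions: (S)-3,3′-bis(2,4,6-triisopropylphenyl)-1,1′-binaphthyl-2,2′-diyl hydrogen phosphate ((S)-TRIP, 10 mol%), 4 Å MS, toluene, 0 °C to rt; then H2O
Reagents that add atoms: none
Why: Chiral phosphoric acid-catalysed propargylation, in which the allenylboronate adds through its CH2 terminus (SE2′, six-membered transition state) and the catalyst should set C3 as S, the existing centres lying 1,4 across the alkene and exerting little influence.

Step 7
Reactants: 12 (4S,5E,7R,8R)-7-[(tert-butyldimethylsilyl)oxy]-5-methyl-8-(propan-2-yl)deca-5,9-dien-1-yn-4-ol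
Product: 14 (5S,6E,8R,9R)-8-[(tert-butyldimethylsilyl)oxy]-6-methyl-9-(propan-2-yl)undeca-6,10-dien-2-yn-5-ol, via dilithium alkoxide acetylide 13 (not isolated)
Conditions: n-BuLi (2.1 equiv), THF, −78 to −20 °C; MeI (1.1 equiv), −78 °C to rt; H2O
Reagents that add atoms: iodomethane, CI
Why: Alkylation of the alkoxide–acetylide dianion should occur at carbon, because the lithium acetylide is far more nucleophilic towards MeI in THF than the lithium alkoxide.

Step 8
Reactants: 14 (5S,6E,8R,9R)-8-[(tert-butyldimethylsilyl)oxy]-6-methyl-9-(propan-2-yl)undeca-6,10-dien-2-yn-5-ol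
Product: 15 (2S)-2-[(2E,4R,5R)-4-[(tert-butyldimethylsilyl)oxy]-5-(propan-2-yl)hepta-2,6-dien-2-yl]-5-methyl-2,3-dihydrofuran
Conditions: (Ph3P)AuNTf2 (2 mol%), THF, 0 °C to rt; Et3N quench, basic alumina
Reagents that add atoms: none
Why: Gold-catalysed 5-endo-dig hydroalkoxylation (cycloisomerisation of a 3-alkyn-1-ol), in which the C3 hydroxyl adds anti to the activated alkyne at C10 and protodeauration gives the endocyclic enol ether, C3 keeping its configuration because none of its bonds is broken.

Step 9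
Reactants: 15 (2S)-2-[(2E,4R,5R)-4-[(tert-butyldimethylsilyl)oxy]-5-(propan-2-yl)hepta-2,6-dien-2-yl]-5-methyl-2,3-dihydrofuran
Product: 18 (1S,2E,4R,5S,8Z)-4-[(tert-butyldimethylsilyl)oxy]-2,8-dimethyl-5-(propan-2-yl)cyclodeca-2,8-dien-1-ol, via B-alkyl borane 16 (not isolated), via macrocyclic borinate 17 (not isolated)
Conditions: 9-BBN-H (1.1 equiv), THF, 0 °C to rt; then slow addition to Ni(cod)2 (20 mol%), 1,3-bis(2,6-diisopropylphenyl)imidazol-2-ylidene (40 mol%), CsF (3 equiv), toluene, 80 °C, 2 mM; then aq. NaOH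
Reagents that add atoms: none
Why: Proposed new method: 9-BBN should hydroborate only the monosubstituted C8=C9 alkene (anti-Markovnikov) to give borane 16; zerovalent nickel carrying the bulky carbene then inserts into the C10(sp2)–O bond of the enol ether, the nickel-bound C3 alkoxide (helped by fluoride) forms the boron ate complex that hands C9 over to nickel within the same molecule, and reductive elimination makes the C9–C10 bond. The closest known reaction types are the nickel-catalysed, stereoretentive ring-opening Kumada coupling of 5-alkyl-2,3-dihydrofurans to homoallylic alcohols and the nickel/carbene-catalysed C–O alkylation of enol ethers by B-alkyl-9-BBN reagents; new is their union in an intramolecular sense, so that opening of the five-membered ring and closure of the ten-membered ring are one event. The carbocycle is closed by reductive elimination from an eleven-membered nickelacycle, an endo-type macrocyclisation at the vinylic carbon, helped by the two rigid trisubstituted alkenes and run under high dilution. No new stereocentre is made: the Z geometry of C1=C10 follows from the ring, in which oxygen and C2 are cis, because C9 replaces oxygen with retention while nickel stays held by the C3 alkoxide, and C3, C6 and C7 are not touched. The step needs hydroboration of the vinyl group only (secured by the rate gap of 9-BBN between a vinyl group and trisubstituted alkenes), insertion into the vinylic and not the allylic C3–O bond (secured by the electron-rich enol ether and the poorly binding trisubstituted C4=C5 alkene) and reductive elimination faster than beta-hydride loss (secured by the bulky carbene). It should deliver the ring, the Z alkene and the free C3 hydroxyl, already set apart from the silylated C6 oxygen, in one operation.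

Step 10
Reactants: 18 (1S,2E,4R,5S,8Z)-4-[(tert-butyldimethylsilyl)oxy]-2,8-dimethyl-5-(propan-2-yl)cyclodeca-2,8-dien-1-ol; 19 (2Z)-2-methylbut-2-enoic acid (angelic acid)
Product: 21 (1S,2E,4R,5S,8Z)-4-[(tert-butyldimethylsilyl)oxy]-2,8-dimethyl-5-(propan-2-yl)cyclodeca-2,8-dien-1-yl (2Z)-2-methylbut-2-enoate, via mixed anhydride 20 (not isolated)
Conditions: 2,4,6-Cl3C6H2COCl, Et3N, toluene, rt; then 18, 70 °C
Reagents that add atoms: none
Why: Yamaguchi-type mixed-anhydride esterification without a nucleophilic amine catalyst, the usual way to acylate hindered secondary alcohols with angelic acid while keeping the Z geometry.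

Step 11
Reactants: 21 (1S,2E,4R,5S,8Z)-4-[(tert-butyldimethylsilyl)oxy]-2,8-dimethyl-5-(propan-2-yl)cyclodeca-2,8-dien-1-yl (2Z)-2-methylbut-2-enoate
Product: 22 (1S,2E,4R,5S,8Z)-4-hydroxy-2,8-dimethyl-5-(propan-2-yl)cyclodeca-2,8-dien-1-yl (2Z)-2-methylbut-2-enoate
Conditions: HF·pyridine, pyridine, THF, 0 °C to rt
Reagents that add atoms: none
Why: Buffered fluoride desilylation should free the C6 hydroxyl under conditions that neither cleave nor isomerise the angelate, and the 1,4 relation across the E alkene rules out acyl migration.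

Step 12
Reactants: 22 (1S,2E,4R,5S,8Z)-4-hydroxy-2,8-dimethyl-5-(propan-2-yl)cyclodeca-2,8-dien-1-yl (2Z)-2-methylbut-2-enoate
Product: 23 (1S,2E,4R,5S,8Z)-4-(acetyloxy)-2,8-dimethyl-5-(propan-2-yl)cyclodeca-2,8-dien-1-yl (2Z)-2-methylbut-2-enoate
Conditions: Ac2O, pyridine, 4-(dimethylamino)pyridine (cat.), CH2Cl2, 0 °C to rt
Reagents that add atoms: acetic anhydride, CC(=O)OC(C)=O
Why: Standard acetylation of the remaining secondary alcohol with retention at C6 should give the target.

**Compound list**

1 | (E)-4-methylpent-2-ene | C/C=C/C(C)C | starting material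
2 | (E)-4-methylpent-2-en-1-ylpotassium | [K+].[CH2-]/C=C/C(C)C | intermediate
3 | 4,4,5,5-tetramethyl-2-[(2E)-4-methylpent-2-en-1-yl]-1,3,2-dioxaborolane | CC(C)/C=C/CB1OC(C)(C)C(C)(C)O1 | intermediate
4 | ethyl (2E)-2-methyl-4-oxobut-2-enoate | CCOC(=O)/C(C)=C/C=O | starting material
5 | pinacol borate ester of 6 (O-boryl homoallylic ether) | CCOC(=O)/C(C)=C/[C@H](OB1OC(C)(C)C(C)(C)O1)[C@H](C(C)C)C=C | intermediate
6 | ethyl (2E,4R,5R)-4-hydroxy-2-methyl-5-(propan-2-yl)hepta-2,6-dienoate | CCOC(=O)/C(C)=C/[C@H](O)[C@H](C(C)C)C=C | intermediate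
7 | ethyl (2E,4R,5R)-4-[(tert-butyldimethylsilyl)oxy]-2-methyl-5-(propan-2-yl)hepta-2,6-dienoate | CCOC(=O)/C(C)=C/[C@H](O[Si](C)(C)C(C)(C)C)[C@H](C(C)C)C=C | intermediate
8 | (2E,4R,5R)-4-[(tert-butyldimethylsilyl)oxy]-2-methyl-5-(propan-2-yl)hepta-2,6-dien-1-ol | OC/C(C)=C/[C@H](O[Si](C)(C)C(C)(C)C)[C@H](C(C)C)C=C | intermediate
9 | (2E,4R,5R)-4-[(tert-butyldimethylsilyl)oxy]-2-methyl-5-(propan-2-yl)hepta-2,6-dienal | O=C/C(C)=C/[C@H](O[Si](C)(C)C(C)(C)C)[C@H](C(C)C)C=C | intermediate
10 | 4,4,5,5-tetramethyl-2-(propa-1,2-dien-1-yl)-1,3,2-dioxaborolane (allenylboronic acid pinacol ester) | C=C=CB1OC(C)(C)C(C)(C)O1 | starting material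
11 | pinacol borate ester of 12 (O-boryl homopropargylic ether) | C#CC[C@H](OB1OC(C)(C)C(C)(C)O1)/C(C)=C/[C@H](O[Si](C)(C)C(C)(C)C)[C@H](C(C)C)C=C | intermediate
12 | (4S,5E,7R,8R)-7-[(tert-butyldimethylsilyl)oxy]-5-methyl-8-(propan-2-yl)deca-5,9-dien-1-yn-4-ol | C#CC[C@H](O)/C(C)=C/[C@H](O[Si](C)(C)C(C)(C)C)[C@H](C(C)C)C=C | intermediate
13 | dilithium alkoxide acetylide of 12 | [Li+].[Li+].[C-]#CC[C@H]([O-])/C(C)=C/[C@H](O[Si](C)(C)C(C)(C)C)[C@H](C(C)C)C=C | intermediate
14 | (5S,6E,8R,9R)-8-[(tert-butyldimethylsilyl)oxy]-6-methyl-9-(propan-2-yl)undeca-6,10-dien-2-yn-5-ol | CC#CC[C@H](O)/C(C)=C/[C@H](O[Si](C)(C)C(C)(C)C)[C@H](C(C)C)C=C | intermediate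
15 | (2S)-2-[(2E,4R,5R)-4-[(tert-butyldimethylsilyl)oxy]-5-(propan-2-yl)hepta-2,6-dien-2-yl]-5-methyl-2,3-dihydrofuran | CC1=CC[C@H](O1)/C(C)=C/[C@H](O[Si](C)(C)C(C)(C)C)[C@H](C(C)C)C=C | intermediate
16 | B-alkyl-9-BBN adduct of 15 (boron on the terminal carbon of the former vinyl group) | CC1=CC[C@H](O1)/C(C)=C/[C@H](O[Si](C)(C)C(C)(C)C)[C@H](C(C)C)CCB1C2CCCC1CCC2 | intermediate
17 | 9-borabicyclo[3.3.1]nonan-9-yl borinate (O-boryl ether) of 18 | C1CCC2CCCC1B2O[C@H]3C/C=C(/C)CC[C@@H](C(C)C)[C@@H](O[Si](C)(C)C(C)(C)C)/C=C/3C | intermediate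
18 | (1S,2E,4R,5S,8Z)-4-[(tert-butyldimethylsilyl)oxy]-2,8-dimethyl-5-(propan-2-yl)cyclodeca-2,8-dien-1-ol | O[C@H]1C/C=C(/C)CC[C@@H](C(C)C)[C@@H](O[Si](C)(C)C(C)(C)C)/C=C/1C | intermediate
19 | (2Z)-2-methylbut-2-enoic acid (angelic acid) | C/C=C(/C)C(=O)O | starting material
20 | (2Z)-2-methylbut-2-enoic 2,4,6-trichlorobenzoic anhydride | C/C=C(/C)C(=O)OC(=O)c1c(Cl)cc(Cl)cc1Cl | intermediate
21 | (1S,2E,4R,5S,8Z)-4-[(tert-butyldimethylsilyl)oxy]-2,8-dimethyl-5-(propan-2-yl)cyclodeca-2,8-dien-1-yl (2Z)-2-methylbut-2-enoate | C/C=C(/C)C(=O)O[C@H]1C/C=C(/C)CC[C@@H](C(C)C)[C@@H](O[Si](C)(C)C(C)(C)C)/C=C/1C | intermediate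
22 | (1S,2E,4R,5S,8Z)-4-hydroxy-2,8-dimethyl-5-(propan-2-yl)cyclodeca-2,8-dien-1-yl (2Z)-2-methylbut-2-enoate | C/C=C(/C)C(=O)O[C@H]1C/C=C(/C)CC[C@@H](C(C)C)[C@@H](O)/C=C/1C | intermediate
23 | (1S,2E,4R,5S,8Z)-4-(acetyloxy)-2,8-dimethyl-5-(propan-2-yl)cyclodeca-2,8-dien-1-yl (2Z)-2-methylbut-2-enoate | C/C=C(/C)C(=O)O[C@H]1C/C=C(/C)CC[C@@H](C(C)C)[C@@H](OC(C)=O)/C=C/1C | target

**Step count and risks**

Total step count: 12. Longest linear sequence: 12 steps (1 to 23).

Steps most likely to fail:

1. Step 9 (Proposed new method). What may go wrong: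
   - insertion of nickel into the allylic C3–O bond instead of the vinylic C10–O bond;
   - beta-hydride loss from the alkylnickel, giving ring-opened but uncyclised material;
   - intermolecular coupling in place of ring closure;
   - thermal [3,3] ring contraction (Cope or oxy-Cope) of the 3-oxygenated cyclodeca-1,5-diene at the coupling temperature.

   Fallback by known chemistry, setting out from 14 and returning at 18. Silylation of 14 with 1,1,3,3-tetramethyldisilazane should give the dimethylsilyl ether F1. [Cp*Ru(MeCN)3]PF6 in CH2Cl2 should bring about intramolecular trans-hydrosilylation in the endo sense to the six-membered cyclic alkenylsiloxane F2, with silicon on C10 and cis to C2. Iododesilylation with N-iodosuccinimide in hexafluoroisopropanol, followed by K2CO3/MeOH, should give the Z vinyl iodide F3 with retention. Protection of the C3 hydroxyl (Et3SiCl, imidazole) gives the triethylsilyl ether F4. 9-BBN-H then gives the B-alkyl borane F5, which under B-alkyl Suzuki–Miyaura macrocyclisation conditions (Pd(dppf)Cl2, AsPh3, Cs2CO3, DMF/THF/H2O, high dilution, rt to 50 °C) should close the ring to the bis-silyl ether F6. Selective removal of the triethylsilyl group (pyridinium p-toluenesulfonate, MeOH, 0 °C) returns 18.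

2. Step 8. What may go wrong:
   - attack of the C4=C5 alkene instead of the hydroxyl on the gold-activated alkyne (1,5-enyne cycloisomerisation);
   - acid-promoted hydration or dimerisation of the enol ether;
   - ionisation of the allylic alcohol.

   Fallback setting out from 12 and returning at 15. Cycloisomerisation of the terminal alkynol through a tungsten vinylidene (W(CO)6, Et3N, THF, irradiation at 350 nm) should give the 5-unsubstituted dihydrofuran F7 without a π-acid that could engage the enyne. Lithiation at the enol ether carbon (t-BuLi, THF, −78 to 0 °C) and quenching with MeI then gives 15; step 7 is not needed on this path.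

3. Step 10. What may go wrong:
   - Z to E isomerisation of the acyl unit in the activated anhydride;
   - slow acylation of the hindered ring alcohol;
   - thermal Cope ring contraction of the cyclodeca-1,5-diene on heating.

   Fallback setting out from 18 and returning at 21. Acylation at room temperature with 2-[bis(2,2,2-trifluoroethoxy)phosphoryl]propanoic acid (N,N′-dicyclohexylcarbodiimide, 4-(dimethylamino)pyridine, CH2Cl2) gives the phosphonopropionate F8. Still–Gennari olefination with acetaldehyde (KN(SiMe3)2, 18-crown-6, THF, −78 °C) should then build the Z-configured 2-methylbut-2-enoate in place and give 21.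

**Further compounds**

F1 | step 9 | dimethylsilyl ether of 14 | CC#CC[C@H](O[SiH](C)C)/C(C)=C/[C@H](O[Si](C)(C)C(C)(C)C)[C@H](C(C)C)C=C
F2 | step 9 | (6S)-6-[(2E,4R,5R)-4-[(tert-butyldimethylsilyl)oxy]-5-(propan-2-yl)hepta-2,6-dien-2-yl]-2,2,3-trimethyl-5,6-dihydro-2H-1,2-oxasiline | CC1=CC[C@H](O[Si]1(C)C)/C(C)=C/[C@H](O[Si](C)(C)C(C)(C)C)[C@H](C(C)C)C=C
F3 | step 9 | (2Z,5S,6E,8R,9R)-8-[(tert-butyldimethylsilyl)oxy]-2-iodo-6-methyl-9-(propan-2-yl)undeca-2,6,10-trien-5-ol | C/C(I)=C/C[C@H](O)/C(C)=C/[C@H](O[Si](C)(C)C(C)(C)C)[C@H](C(C)C)C=C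
F4 | step 9 | triethylsilyl ether of F3 | C/C(I)=C/C[C@H](O[Si](CC)(CC)CC)/C(C)=C/[C@H](O[Si](C)(C)C(C)(C)C)[C@H](C(C)C)C=C
F5 | step 9 | B-alkyl-9-BBN adduct of F4 (boron on the terminal carbon of the former vinyl group) | C/C(I)=C/C[C@H](O[Si](CC)(CC)CC)/C(C)=C/[C@H](O[Si](C)(C)C(C)(C)C)[C@H](C(C)C)CCB1C2CCCC1CCC2
F6 | step 9 | triethylsilyl ether of 18 | CC[Si](CC)(CC)O[C@H]1C/C=C(/C)CC[C@@H](C(C)C)[C@@H](O[Si](C)(C)C(C)(C)C)/C=C/1C
F7 | step 8 | (2S)-2-[(2E,4R,5R)-4-[(tert-butyldimethylsilyl)oxy]-5-(propan-2-yl)hepta-2,6-dien-2-yl]-2,3-dihydrofuran | C1=CC[C@H](O1)/C(C)=C/[C@H](O[Si](C)(C)C(C)(C)C)[C@H](C(C)C)C=C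
F8 | step 10 | 2-[bis(2,2,2-trifluoroethoxy)phosphoryl]propanoate ester of 18 | CC(C(=O)O[C@H]1C/C=C(/C)CC[C@@H](C(C)C)[C@@H](O[Si](C)(C)C(C)(C)C)/C=C/1C)P(=O)(OCC(F)(F)F)OCC(F)(F)F
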